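**Strategy.** The 42-membered macrolactone is opened at C37–C38, the sp3–sp2 bond joining the unfunctionalised C32–C37 hexamethylene chain to the isolated (Z)-C38=C39 olefin of the ring. One intramolecular B-alkyl Suzuki–Miyaura coupling closes this ring: 9-BBN hydroborates the only terminal alkene (C36=C37) of a linear seco-ester and Pd(0) joins C37 to the (Z)-C38 vinyl iodide with retention, fixing the 38Z geometry. The precursor is a dodeca-TBS ester made by Still–Gennari union (C2=C3) of a C3–C37 (Z)-enal, grown from a two-directionally allylated all-anti polyol and an iteratively allylated/hydroformylated 1,5-polyol joined by aldol, with a C38–C50 phosphonoacetate.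

Key step: step 39

Remark 1: atom numbers C1–C50 follow the target chain (C1 = lactone carbonyl, C41 = carbon bearing the lactone oxygen, C50 = terminal methyl); TBS = tert-butyldimethylsilyl, TBSO = its ether.
Remark 2 (assumption): bis(2,2,2-trifluoroethyl)phosphonoacetic acid and 2-(1,3-dioxolan-2-yl)ethanol are taken as purchasable. For the chiral catalysts and reagents (Ir/Cl,MeO-BIPHEP, Ipc2BCl, TRIP) the hand named is the one assumed to give the configuration drawn in the SMILES; its antipode would be used if a model reaction showed the opposite sense.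

**Part A – C4–C15 polyol (steps 1–7)**

Step 1
Reactants: 1 propane-1,3-diol
Product: 2 (4R,6R)-nona-1,8-diene-4,6-diol
Conditions: allyl acetate (10 equiv), [Ir(cod)Cl]2 (5 mol %), (R)-Cl,MeO-BIPHEP (10 mol %), 4-chloro-3-nitrobenzoic acid (20 mol %), Cs2CO3 (40 mol %), 1,4-dioxane, 90 °C
Reagents that add atoms: allyl acetate, C=CCOC(C)=O
Why: Krische iridium-catalysed transfer-hydrogenative double allylation from the alcohol oxidation level should set C9 and C11 under catalyst control as the C2-symmetric anti diol, the second allylation upgrading the ee.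

Step 2
Reactants: 2 (4R,6R)-nona-1,8-diene-4,6-diol
Product: 3 (4R,6R)-4,6-bis(TBSO)nona-1,8-diene
Conditions: TBSCl, imidazole, DMF, rt
Reagents that add atoms: tert-butyldimethylsilyl chloride, CC(C)(C)[Si](C)(C)Cl
Why: Standard silylation of both secondary alcohols; no stereocentre is touched.

Step 3
Reactants: 3 (4R,6R)-4,6-bis(TBSO)nona-1,8-diene
Product: 5 (3R,5R)-3,5-bis(TBSO)heptane-1,7-diol, via bis-ozonide 4 (not isolated)
Conditions: O3, CH2Cl2, −78 °C; then NaBH4, MeOH, −78 °C → rt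
Reagents that add atoms: ozone, [O-][O+]=O
Why: Ozonolysis of both terminal olefins with reductive borohydride work-up should give the C2-symmetric primary diol (C7/C13) needed for the next allylation.

Step 4
Reactants: 5 (3R,5R)-3,5-bis(TBSO)heptane-1,7-diol
Product: 6 (4S,6R,8R,10S)-6,8-bis(TBSO)trideca-1,12-diene-4,10-diol
Conditions: allyl acetate (10 equiv), [Ir(cod)Cl]2, (S)-Cl,MeO-BIPHEP, 4-chloro-3-nitrobenzoic acid, Cs2CO3, 1,4-dioxane, 90 °C
Reagents that add atoms: allyl acetate, C=CCOC(C)=O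
Why: A second two-directional Krische allylation with the antipodal catalyst should override the substrate and place the new C7 and C13 carbinols 1,3-anti to C9 and C11, completing the all-anti tetrad.

Step 5
Reactants: 6 (4S,6R,8R,10S)-6,8-bis(TBSO)trideca-1,12-diene-4,10-diol
Product: 7 (4S,6R,8R,10S)-4,6,8,10-tetrakis(TBSO)trideca-1,12-diene
Conditions: TBSOTf, 2,6-lutidine, CH2Cl2, −78 → 0 °C
Reagents that add atoms: tert-butyldimethylsilyl triflate, CC(C)(C)[Si](C)(C)OS(=O)(=O)C(F)(F)F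
Why: Silyl triflate silylation of the two homoallylic alcohols; no stereocentre is touched.

Step 6
Reactants: 7 (4S,6R,8R,10S)-4,6,8,10-tetrakis(TBSO)trideca-1,12-diene
Product: 9 (3R,5S,7S,9R)-3,5,7,9-tetrakis(TBSO)undecanedial, via bis-ozonide 8 (not isolated)
Conditions: O3, CH2Cl2, −78 °C; then PPh3, −78 °C → rt
Reagents that add atoms: ozone, [O-][O+]=O
Why: Ozonolysis with phosphine reduction should give the C2-symmetric C5/C15 dialdehyde without epimerisable centres.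

Step 7
Reactants: 9 (3R,5S,7S,9R)-3,5,7,9-tetrakis(TBSO)undecanedial
Product: 10 (3R,5S,7R,9S,11Z)-12-iodo-3,5,7,9-tetrakis(TBSO)tridec-11-enal
Conditions: EtPPh3I, n-BuLi, THF, rt; I2, −78 °C; NaHMDS, −78 → −20 °C; ylide added to 9 (3 equiv), THF, −78 °C; recovered 9 recycled
Reagents that add atoms: ethyltriphenylphosphonium iodide, CC[P+](c1ccccc1)(c1ccccc1)c1ccccc1.[I-]; iodine, II
Why: Stork–Zhao olefination with Ph3P=C(I)CH3 should give the (Z)-2-iodo-2-alkene (C4=C5); the two formyl groups of 9 are homotopic, so mono-olefination gives a single compound, and excess dialdehyde with inverse addition limits bis-olefination.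

**Part B – C16–C37 methyl ketone (steps 8–23)**

Step 8
Reactants: 11 2-(1,3-dioxolan-2-yl)ethan-1-ol
Product: 12 (2R)-1-(1,3-dioxolan-2-yl)pent-4-en-2-ol
Conditions: allyl acetate, [Ir(cod)Cl]2, (R)-Cl,MeO-BIPHEP, 4-chloro-3-nitrobenzoic acid, Cs2CO3, THF, 100 °C
Reagents that add atoms: allyl acetate, C=CCOC(C)=O
Why: Krische allylation of the primary alcohol with the same catalyst hand as step 1 should set C23; the cyclic acetal masks C21 and resists β-elimination in the transient aldehyde.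

Step 9
Reactants: 12 (2R)-1-(1,3-dioxolan-2-yl)pent-4-en-2-ol
Product: 13 2-[(2R)-2-(TBSO)pent-4-en-1-yl]-1,3-dioxolane
Conditions: TBSCl, imidazole, DMF, rt
Reagents that add atoms: tert-butyldimethylsilyl chloride, CC(C)(C)[Si](C)(C)Cl
Why: Standard silylation; no stereocentre is touched.

Step 10
Reactants: 13 2-[(2R)-2-(TBSO)pent-4-en-1-yl]-1,3-dioxolane
Product: 14 (5R)-5-(TBSO)-6-(1,3-dioxolan-2-yl)hexanal
Conditions: Rh(acac)(CO)2 (1 mol %), BIPHEPHOS (3 mol %), CO/H2 (1:1, 10 bar), toluene, 70 °C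
Reagents that add atoms: carbon monoxide, [C-]#[O+]
Why: Linear-selective Rh/bisphosphite hydroformylation should homologate the terminal olefin by one carbon to the C27 aldehyde, giving the three-methylene spacing of the 1,5-polyol.

Step 11
Reactants: 14 (5R)-5-(TBSO)-6-(1,3-dioxolan-2-yl)hexanal
Product: 15 (4S,8R)-8-(TBSO)-9-(1,3-dioxolan-2-yl)non-1-en-4-ol
Conditions: allyl acetate, [Ir(cod)Cl]2, (R)-Cl,MeO-BIPHEP, 4-chloro-3-nitrobenzoic acid, Cs2CO3, i-PrOH (2 equiv), THF, 100 °C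
Reagents that add atoms: allyl acetate, C=CCOC(C)=O
Why: Krische allylation from the aldehyde oxidation level (isopropanol as terminal reductant) with the same catalyst should set C27 in the same spatial sense as C23.

Step 12
Reactants: 15 (4S,8R)-8-(TBSO)-9-(1,3-dioxolan-2-yl)non-1-en-4-ol
Product: 16 2-[(2R,6S)-2,6-bis(TBSO)non-8-en-1-yl]-1,3-dioxolane
Conditions: TBSCl, imidazole, DMF, rt
Reagents that add atoms: tert-butyldimethylsilyl chloride, CC(C)(C)[Si](C)(C)Cl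
Why: Standard silylation; no stereocentre is touched.

Step 13
Reactants: 16 2-[(2R,6S)-2,6-bis(TBSO)non-8-en-1-yl]-1,3-dioxolane
Product: 17 (5S,9R)-5,9-bis(TBSO)-10-(1,3-dioxolan-2-yl)decanal
Conditions: Rh(acac)(CO)2 (1 mol %), BIPHEPHOS (3 mol %), CO/H2 (1:1, 10 bar), toluene, 70 °C
Reagents that add atoms: carbon monoxide, [C-]#[O+]
Why: Second linear-selective hydroformylation should give the C31 aldehyde.

Step 14
Reactants: 17 (5S,9R)-5,9-bis(TBSO)-10-(1,3-dioxolan-2-yl)decanal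
Product: 18 (4S,8R,12R)-8,12-bis(TBSO)-13-(1,3-dioxolan-2-yl)tridec-1-en-4-ol
Conditions: allyl acetate, [Ir(cod)Cl]2, (R)-Cl,MeO-BIPHEP, 4-chloro-3-nitrobenzoic acid, Cs2CO3, i-PrOH (2 equiv), THF, 100 °C
Reagents that add atoms: allyl acetate, C=CCOC(C)=O
Why: Third Krische allylation with the same catalyst should set C31, so one catalyst fixes C23, C27 and C31.

Step 15
Reactants: 18 (4S,8R,12R)-8,12-bis(TBSO)-13-(1,3-dioxolan-2-yl)tridec-1-en-4-ol
Product: 19 2-[(2R,6R,10S)-2,6,10-tris(TBSO)tridec-12-en-1-yl]-1,3-dioxolane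
Conditions: TBSCl, imidazole, DMF, rt
Reagents that add atoms: tert-butyldimethylsilyl chloride, CC(C)(C)[Si](C)(C)Cl
Why: Standard silylation; no stereocentre is touched.

Step 16
Reactants: 19 2-[(2R,6R,10S)-2,6,10-tris(TBSO)tridec-12-en-1-yl]-1,3-dioxolane
Product: 21 2-[(2R,6R,10R)-2,6,10-tris(TBSO)hexadec-15-en-1-yl]-1,3-dioxolane, via alkyl-9-BBN borane 20 (not isolated)
Conditions: 9-BBN, THF, 0 °C → rt; then allyl diethyl phosphate, CuOAc (10 mol %), KOtBu, THF, 60 °C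
Reagents that add atoms: allyl diethyl phosphate, C=CCOP(=O)(OCC)OCC
Why: Anti-Markovnikov hydroboration followed by copper-catalysed allyl–alkyl coupling of the alkylborate (B→Cu transmetalation, then allylic substitution) should extend the chain to the hex-5-enyl tail C32–C37.

Step 17
Reactants: 21 2-[(2R,6R,10R)-2,6,10-tris(TBSO)hexadec-15-en-1-yl]-1,3-dioxolane
Product: 23 (3R,7R,11R)-3,7,11-tris(TBSO)heptadec-16-enal, via collidinium acetal salt 22 (not isolated)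
Conditions: TESOTf, 2,4,6-collidine, CH2Cl2, 0 °C; then H2O
Reagents that add atoms: water, O
Why: Silyl-triflate/collidine opening of the aldehyde acetal to a pyridinium N,O-acetal and its hydrolysis should release the C21 aldehyde under non-acidic conditions that spare the TBS ethers and avoid β-elimination.

Step 18
Reactants: 23 (3R,7R,11R)-3,7,11-tris(TBSO)heptadec-16-enal
Product: 24 (2Z,5R,9R,13R)-2-iodo-5,9,13-tris(TBSO)nonadeca-2,18-diene
Conditions: EtPPh3I, n-BuLi, THF, rt; I2, −78 °C; NaHMDS, −78 → −20 °C; then 23, −78 °C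
Reagents that add atoms: ethyltriphenylphosphonium iodide, CC[P+](c1ccccc1)(c1ccccc1)c1ccccc1.[I-]; iodine, II
Why: Stork–Zhao olefination should give the (Z)-2-iodo-2-alkene, fixing the C20=C21 geometry (iodine cis to C22).

Step 19
Reactants: 24 (2Z,5R,9R,13R)-2-iodo-5,9,13-tris(TBSO)nonadeca-2,18-diene
Product: 26 (2Z,5R,9R,13R)-2-methyl-5,9,13-tris(TBSO)nonadeca-2,18-dienal, via vinyllithium 25 (not isolated)
Conditions: t-BuLi (2.1 equiv), Et2O, −78 °C; then DMF, −78 → 0 °C; aq NH4Cl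
Reagents that add atoms: N,N-dimethylformamide, CN(C)C=O
Why: Iodine–lithium exchange and formylation both proceed with retention at the sp2 carbon, so the (Z)-α-methyl enal (C19) should result.

Step 20
Reactants: 26 (2Z,5R,9R,13R)-2-methyl-5,9,13-tris(TBSO)nonadeca-2,18-dienal
Product: 27 (4S)-4-benzyl-3-[(2S,3S,4Z,7R,11R,15R)-3-hydroxy-2,4-dimethyl-7,11,15-tris(TBSO)henicosa-4,20-dienoyl]-1,3-thiazolidine-2-thione
Conditions: (S)-4-benzyl-3-propanoyl-1,3-thiazolidine-2-thione, TiCl4 (1.05 equiv), i-Pr2NEt (1.1 equiv), NMP (1.0 equiv), CH2Cl2, 0 °C; then 26, −78 → 0 °C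
Reagents that add atoms: (S)-4-benzyl-3-propanoyl-1,3-thiazolidine-2-thione, CCC(=O)N1[C@@H](Cc2ccccc2)CSC1=S
Why: Crimmins titanium aldol of the (Z)-chlorotitanium enolate through a non-chelated chair transition state should give the "Evans-syn" adduct, the auxiliary setting C18 and C19 (18,19-syn).

Step 21
Reactants: 27 the aldol adduct
Product: 28 (2S,3S,4Z,7R,11R,15R)-3-hydroxy-N-methoxy-N,2,4-trimethyl-7,11,15-tris(TBSO)henicosa-4,20-dienamide
Conditions: MeONHMe·HCl, imidazole, CH2Cl2, rt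
Reagents that add atoms: N,O-dimethylhydroxylamine hydrochloride, CNOC.Cl
Why: The activated N-acyl thiazolidinethione should undergo direct aminolysis to the Weinreb amide without epimerising C18.

Step 22
Reactants: 28 the Weinreb amide
Product: 29 (2S,3S,4Z,7R,11R,15R)-N-methoxy-N,2,4-trimethyl-3,7,11,15-tetrakis(TBSO)henicosa-4,20-dienamide
Conditions: TBSOTf, 2,6-lutidine, CH2Cl2, −78 → 0 °C
Reagents that add atoms: tert-butyldimethylsilyl triflate, CC(C)(C)[Si](C)(C)OS(=O)(=O)C(F)(F)F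
Why: Silylation of the allylic C19 alcohol; no stereocentre is touched.

Step 23
Reactants: 29 the silylated Weinreb amide
Product: 30 (3S,4S,5Z,8R,12R,16R)-3,5-dimethyl-4,8,12,16-tetrakis(TBSO)docosa-5,21-dien-2-one
Conditions: MeMgBr, THF, 0 °C
Reagents that add atoms: methylmagnesium bromide, C[Mg]Br
Why: Weinreb ketone synthesis; the chelated tetrahedral intermediate prevents over-addition and the methyl group becomes C16.

**Part C – union to the C3–C37 enal (steps 24–27)**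

Step 24
Reactants: 30 the C16–C37 methyl ketone; 10 the C4–C15 iodo-aldehyde
Product: 32 C4–C37 β-hydroxy ketone (15-hydroxy-17-oxo; (Z)-C4 iodide; TBS ethers at O7, O9, O11, O13, O19, O23, O27, O31), via boron enolate 31 (not isolated)
Conditions: (−)-Ipc2BCl (matched hand), Et3N, Et2O, −78 → 0 °C; then 10, −78 → −20 °C; H2O2, pH 7 buffer, MeOH, 0 °C
Reagents that add atoms: none
Why: Kinetic boron enolisation at the methyl group (C16) and aldol addition through a chair transition state should set C15 by the matched pairing of the enolate's 1,4-syn bias (C18 methyl) with the Ipc ligands, which is also the 1,3-anti (Felkin-type) sense for the β-silyloxy aldehyde.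

Step 25
Reactants: 32 the β-hydroxy ketone
Product: 33 C4–C37 15,17-anti diol
Conditions: Me4NBH(OAc)3, MeCN/AcOH (1:1), −30 °C
Reagents that add atoms: none
Why: Evans–Saksena reduction: the borohydride exchanges onto the C15 hydroxyl and delivers hydride intramolecularly through a chair transition state, which should set C17 anti to C15.

Step 26
Reactants: 33 the 15,17-diol
Product: 34 C4–C37 deca-TBS (Z)-vinyl iodide
Conditions: TBSOTf, 2,6-lutidine, CH2Cl2, −78 °C → rt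
Reagents that add atoms: tert-butyldimethylsilyl triflate, CC(C)(C)[Si](C)(C)OS(=O)(=O)C(F)(F)F
Why: Exhaustive silylation of the two remaining secondary alcohols; no stereocentre is touched.

Step 27
Reactants: 34 the deca-TBS vinyl iodide
Product: 36 C3–C37 (Z)-enal, via vinyllithium 35 (not isolated)
Conditions: t-BuLi (2.1 equiv), Et2O, −78 °C; then DMF, −78 → 0 °C; aq NH4Cl
Reagents that add atoms: N,N-dimethylformamide, CN(C)C=O
Why: Stereoretentive iodine–lithium exchange and formylation should give the (4Z)-enal; the substrate now carries only silyl ethers and olefins, which tolerate t-BuLi at −78 °C.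

**Part D – C38–C50 phosphonoacetate (steps 28–37)**

Step 28
Reactants: 37 (2R)-2-methyloxirane
Product: 38 (2R)-non-8-en-2-ol
Conditions: hex-5-en-1-ylmagnesium bromide, CuI (10 mol %), THF, −30 → 0 °C
Reagents that add atoms: hex-5-en-1-ylmagnesium bromide, C=CCCCC[Mg]Br
Why: Copper-catalysed Grignard opening at the unsubstituted epoxide carbon leaves the C49 stereocentre untouched.

Step 29
Reactants: 38 (2R)-non-8-en-2-ol
Product: 39 (2R)-2-(TBSO)non-8-ene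
Conditions: TBSCl, imidazole, DMF, rt
Reagents that add atoms: tert-butyldimethylsilyl chloride, CC(C)(C)[Si](C)(C)Cl
Why: Standard silylation; no stereocentre is touched.

Step 30
Reactants: 39 (2R)-2-(TBSO)non-8-ene
Product: 41 (7R)-7-(TBSO)octanal, via ozonide 40 (not isolated)
Conditions: O3, CH2Cl2, −78 °C; then PPh3, −78 °C → rt
Reagents that add atoms: ozone, [O-][O+]=O
Why: Ozonolysis of the only olefin should give the C43 aldehyde.

Step 31
Reactants: 41 (7R)-7-(TBSO)octanal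
Product: 42 (4S)-4-benzyl-3-[(2S,3R,9R)-3-hydroxy-2-methyl-9-(TBSO)decanoyl]-1,3-thiazolidine-2-thione
Conditions: (S)-4-benzyl-3-propanoyl-1,3-thiazolidine-2-thione, TiCl4 (1.05 equiv), i-Pr2NEt (1.1 equiv), NMP (1.0 equiv), CH2Cl2, 0 °C; then 41, −78 → 0 °C
Reagents that add atoms: (S)-4-benzyl-3-propanoyl-1,3-thiazolidine-2-thione, CCC(=O)N1[C@@H](Cc2ccccc2)CSC1=S
Why: Crimmins "Evans-syn" titanium aldol; the auxiliary should set C42 and C43 (42,43-syn) through the non-chelated chair transition state.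

Step 32
Reactants: 42 the aldol adduct
Product: 43 (4S)-4-benzyl-3-[(2S,3R,9R)-3,9-bis(TBSO)-2-methyldecanoyl]-1,3-thiazolidine-2-thione
Conditions: TBSOTf, 2,6-lutidine, CH2Cl2, −78 → 0 °C
Reagents that add atoms: tert-butyldimethylsilyl triflate, CC(C)(C)[Si](C)(C)OS(=O)(=O)C(F)(F)F
Why: Silylation of the C43 alcohol; no stereocentre is touched.

Step 33
Reactants: 43 the silylated thioimide
Product: 44 (2S,3R,9R)-3,9-bis(TBSO)-2-methyldecanal
Conditions: DIBAL-H, CH2Cl2, −78 °C; Rochelle salt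
Reagents that add atoms: none
Why: N-Acyl thiazolidinethiones are reduced by DIBAL-H directly to aldehydes through a stable tetrahedral aluminate, so the C41 aldehyde should form without epimerising C42.

Step 34
Reactants: 44 (2S,3R,9R)-3,9-bis(TBSO)-2-methyldecanal
Product: 45 (4S,5R,6R,12R)-6,12-bis(TBSO)-5-methyltridec-1-yn-4-ol
Conditions: allenylboronic acid pinacol ester (1.5 equiv), (S)-TRIP (10 mol %), 4 Å MS, toluene, 0 °C → rt
Reagents that add atoms: allenylboronic acid pinacol ester, C=C=CB1OC(C)(C)C(C)(C)O1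
Why: Chiral phosphoric acid-catalysed propargylboration through a closed six-membered SE2′ transition state should give only the homopropargylic alcohol; the catalyst directs Si-face attack, which is also the Felkin–Anh face of the α-methyl aldehyde, so C41 is set 41,42-syn (matched).

Step 35
Reactants: 45 the homopropargylic alcohol
Product: 46 (4S,5R,6R,12R)-1-iodo-6,12-bis(TBSO)-5-methyltridec-1-yn-4-ol
Conditions: NIS, AgNO3 (10 mol %), acetone, rt, dark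
Reagents that add atoms: N-iodosuccinimide, O=C1CCC(=O)N1I
Why: Silver-catalysed iodination of the terminal alkyne via the silver acetylide; the free alcohol is tolerated.

Step 36
Reactants: 46 the iodoalkyne
Product: 47 (1Z,4S,5R,6R,12R)-1-iodo-6,12-bis(TBSO)-5-methyltridec-1-en-4-ol
Conditions: 2-nitrobenzenesulfonylhydrazide, Et3N, THF/i-PrOH, rt
Reagents that add atoms: none
Why: Diimide generated in the flask transfers H2 in a concerted syn fashion to the iodoalkyne, which should give the (Z)-vinyl iodide (C38=C39); no other π-bond is present.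

Step 37
Reactants: 47 the (Z)-iodo alcohol
Product: 48 (1Z,4S,5R,6R,12R)-1-iodo-6,12-bis(TBSO)-5-methyltridec-1-en-4-yl [bis(2,2,2-trifluoroethoxy)phosphoryl]acetate
Conditions: bis(2,2,2-trifluoroethyl)phosphonoacetic acid, DCC, DMAP (cat.), CH2Cl2, 0 °C → rt
Reagents that add atoms: bis(2,2,2-trifluoroethyl)phosphonoacetic acid, OC(=O)CP(=O)(OCC(F)(F)F)OCC(F)(F)F
Why: Carbodiimide esterification of the hindered C41 alcohol, which runs through the reactive phosphonoketene; no stereocentre is affected.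

**Part E – union, ring closure, deprotection (steps 38–40)**

Step 38
Reactants: 48 the C38–C50 phosphonoacetate; 36 the C3–C37 (Z)-enal
Product: 50 seco-ester (C1–C37 (2Z,4Z)-dienoate of the C41 alcohol; terminal C36=C37 alkene; (Z)-C38 vinyl iodide; twelve TBS ethers), via potassium phosphonate carbanion 49 (not isolated)
Conditions: KHMDS, 18-crown-6, THF, −78 °C; then 36, −78 °C
Reagents that add atoms: none
Why: Still–Gennari olefination: the electron-poor bis(trifluoroethyl)phosphonate eliminates from the kinetic adduct faster than it equilibrates, which should give the (2Z)-enoate and hence the (2Z,4Z)-dienoate while joining the two halves.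

Step 39
Reactants: 50 the seco-ester
Product: 52 dodeca-TBS 42-membered macrolactone, via C37 alkyl-9-BBN borane 51 (not isolated)
Conditions: 9-BBN dimer (2.5 equiv B–H), THF, rt; H2O quench; then syringe-pump addition over 12 h to Pd(dppf)Cl2·CH2Cl2 (30 mol %), AsPh3 (60 mol %), Cs2CO3 (6 equiv), DMF/THF/H2O, 45 °C, 1 mM
Reagents that add atoms: none
Why: 9-BBN should add anti-Markovnikov to the only monosubstituted alkene (C36=C37), and the resulting borane is then fed slowly to Pd(0) and base, where oxidative addition into the C38–I bond, base-assisted transmetalation of the primary alkyl group and reductive elimination forge C37–C38. The closest known reaction type is the intramolecular B-alkyl Suzuki–Miyaura macrocyclisation of ω-alkenyl vinyl iodides. The 42-membered ring closes end-to-end by reductive elimination from a macrocyclic alkyl(alkenyl)palladium species, and high dilution with slow addition favours cyclisation over oligomerisation. No stereocentre is formed, and the 38Z geometry is carried over from the vinyl iodide because oxidative addition and reductive elimination are stereoretentive. The step needs chemoselective hydroboration, which the substitution pattern secures (trisubstituted C4=C5 and C20=C21, the electron-poor dienoate and the internal iodo-olefin react far more slowly with 9-BBN). It also needs the (2Z,4Z)-dienoate ester to survive, which the mild carbonate/AsPh3/dppf system at 45 °C should allow while dppf suppresses β-hydride elimination.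

Step 40
Reactants: 52 the dodeca-TBS macrolactone
Product: 53 CNP0392687.2 (target)
Conditions: HF·pyridine (excess), pyridine, THF, 0 °C → rt
Reagents that add atoms: none
Why: Buffered fluoride cleavage of all twelve silyl ethers under mildly acidic conditions should spare the (2Z,4Z)-dienoate lactone and the allylic C19 alcohol and avoid base-induced acyl migration.

**Compound list**

1 | propane-1,3-diol | OCCCO | starting material
2 | (4R,6R)-nona-1,8-diene-4,6-diol | C=CC[C@@H](O)C[C@H](O)CC=C | intermediate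
3 | (4R,6R)-4,6-bis(TBSO)nona-1,8-diene | C=CC[C@@H](O[Si](C)(C)C(C)(C)C)C[C@H](O[Si](C)(C)C(C)(C)C)CC=C | intermediate
4 | bis-ozonide of 3 (not isolated) | C1OC(C[C@@H](O[Si](C)(C)C(C)(C)C)C[C@H](O[Si](C)(C)C(C)(C)C)CC2OCOO2)OO1 | intermediate
5 | (3R,5R)-3,5-bis(TBSO)heptane-1,7-diol | OCC[C@@H](O[Si](C)(C)C(C)(C)C)C[C@H](O[Si](C)(C)C(C)(C)C)CCO | intermediate
6 | (4S,6R,8R,10S)-6,8-bis(TBSO)trideca-1,12-diene-4,10-diol | C=CC[C@H](O)C[C@@H](O[Si](C)(C)C(C)(C)C)C[C@H](O[Si](C)(C)C(C)(C)C)C[C@@H](O)CC=C | intermediate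
7 | (4S,6R,8R,10S)-4,6,8,10-tetrakis(TBSO)trideca-1,12-diene | C=CC[C@H](O[Si](C)(C)C(C)(C)C)C[C@@H](O[Si](C)(C)C(C)(C)C)C[C@H](O[Si](C)(C)C(C)(C)C)C[C@@H](O[Si](C)(C)C(C)(C)C)CC=C | intermediate
8 | bis-ozonide of 7 (not isolated) | C1OC(C[C@H](O[Si](C)(C)C(C)(C)C)C[C@@H](O[Si](C)(C)C(C)(C)C)C[C@H](O[Si](C)(C)C(C)(C)C)C[C@@H](O[Si](C)(C)C(C)(C)C)CC2OCOO2)OO1 | intermediate
9 | (3R,5S,7S,9R)-3,5,7,9-tetrakis(TBSO)undecanedial (C5–C15) | O=CC[C@H](O[Si](C)(C)C(C)(C)C)C[C@@H](O[Si](C)(C)C(C)(C)C)C[C@H](O[Si](C)(C)C(C)(C)C)C[C@@H](O[Si](C)(C)C(C)(C)C)CC=O | intermediate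
10 | (3R,5S,7R,9S,11Z)-12-iodo-3,5,7,9-tetrakis(TBSO)tridec-11-enal (C4–C15) | C/C(I)=C/C[C@H](O[Si](C)(C)C(C)(C)C)C[C@@H](O[Si](C)(C)C(C)(C)C)C[C@H](O[Si](C)(C)C(C)(C)C)C[C@@H](O[Si](C)(C)C(C)(C)C)CC=O | intermediate
11 | 2-(1,3-dioxolan-2-yl)ethan-1-ol | OCCC1OCCO1 | starting material
12 | (2R)-1-(1,3-dioxolan-2-yl)pent-4-en-2-ol | O1CCOC1C[C@H](O)CC=C | intermediate
13 | 2-[(2R)-2-(TBSO)pent-4-en-1-yl]-1,3-dioxolane | O1CCOC1C[C@H](O[Si](C)(C)C(C)(C)C)CC=C | intermediate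
14 | (5R)-5-(TBSO)-6-(1,3-dioxolan-2-yl)hexanal | O1CCOC1C[C@H](O[Si](C)(C)C(C)(C)C)CCCC=O | intermediate
15 | (4S,8R)-8-(TBSO)-9-(1,3-dioxolan-2-yl)non-1-en-4-ol | O1CCOC1C[C@H](O[Si](C)(C)C(C)(C)C)CCC[C@H](O)CC=C | intermediate
16 | 2-[(2R,6S)-2,6-bis(TBSO)non-8-en-1-yl]-1,3-dioxolane | O1CCOC1C[C@H](O[Si](C)(C)C(C)(C)C)CCC[C@H](O[Si](C)(C)C(C)(C)C)CC=C | intermediate
17 | (5S,9R)-5,9-bis(TBSO)-10-(1,3-dioxolan-2-yl)decanal | O1CCOC1C[C@H](O[Si](C)(C)C(C)(C)C)CCC[C@H](O[Si](C)(C)C(C)(C)C)CCCC=O | intermediate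
18 | (4S,8R,12R)-8,12-bis(TBSO)-13-(1,3-dioxolan-2-yl)tridec-1-en-4-ol | O1CCOC1C[C@H](O[Si](C)(C)C(C)(C)C)CCC[C@H](O[Si](C)(C)C(C)(C)C)CCC[C@H](O)CC=C | intermediate
19 | 2-[(2R,6R,10S)-2,6,10-tris(TBSO)tridec-12-en-1-yl]-1,3-dioxolane | O1CCOC1C[C@H](O[Si](C)(C)C(C)(C)C)CCC[C@H](O[Si](C)(C)C(C)(C)C)CCC[C@H](O[Si](C)(C)C(C)(C)C)CC=C | intermediate
20 | alkyl-9-BBN borane from 19 (not isolated) | O1CCOC1C[C@H](O[Si](C)(C)C(C)(C)C)CCC[C@H](O[Si](C)(C)C(C)(C)C)CCC[C@H](O[Si](C)(C)C(C)(C)C)CCCB1C2CCCC1CCC2 | intermediate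
21 | 2-[(2R,6R,10R)-2,6,10-tris(TBSO)hexadec-15-en-1-yl]-1,3-dioxolane | O1CCOC1C[C@H](O[Si](C)(C)C(C)(C)C)CCC[C@H](O[Si](C)(C)C(C)(C)C)CCC[C@H](O[Si](C)(C)C(C)(C)C)CCCCC=C | intermediate
22 | 2,4,6-collidinium N,O-acetal triflate from 21 (not isolated; C21 epimers) | Cc1cc(C)cc(C)[n+]1C(OCCO[Si](CC)(CC)CC)C[C@H](O[Si](C)(C)C(C)(C)C)CCC[C@H](O[Si](C)(C)C(C)(C)C)CCC[C@H](O[Si](C)(C)C(C)(C)C)CCCCC=C.[O-]S(=O)(=O)C(F)(F)F | intermediate
23 | (3R,7R,11R)-3,7,11-tris(TBSO)heptadec-16-enal (C21–C37) | O=CC[C@H](O[Si](C)(C)C(C)(C)C)CCC[C@H](O[Si](C)(C)C(C)(C)C)CCC[C@H](O[Si](C)(C)C(C)(C)C)CCCCC=C | intermediate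
24 | (2Z,5R,9R,13R)-2-iodo-5,9,13-tris(TBSO)nonadeca-2,18-diene | C/C(I)=C/C[C@H](O[Si](C)(C)C(C)(C)C)CCC[C@H](O[Si](C)(C)C(C)(C)C)CCC[C@H](O[Si](C)(C)C(C)(C)C)CCCCC=C | intermediate
25 | (Z)-vinyllithium from 24 (not isolated) | [Li]/C(C)=C\C[C@H](O[Si](C)(C)C(C)(C)C)CCC[C@H](O[Si](C)(C)C(C)(C)C)CCC[C@H](O[Si](C)(C)C(C)(C)C)CCCCC=C | intermediate
26 | (2Z,5R,9R,13R)-2-methyl-5,9,13-tris(TBSO)nonadeca-2,18-dienal (C19–C37) | O=C/C(C)=C\C[C@H](O[Si](C)(C)C(C)(C)C)CCC[C@H](O[Si](C)(C)C(C)(C)C)CCC[C@H](O[Si](C)(C)C(C)(C)C)CCCCC=C | intermediate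
27 | (4S)-4-benzyl-3-[(2S,3S,4Z,7R,11R,15R)-3-hydroxy-2,4-dimethyl-7,11,15-tris(TBSO)henicosa-4,20-dienoyl]-1,3-thiazolidine-2-thione | S=C1SC[C@H](Cc2ccccc2)N1C(=O)[C@@H](C)[C@H](O)/C(C)=C\C[C@H](O[Si](C)(C)C(C)(C)C)CCC[C@H](O[Si](C)(C)C(C)(C)C)CCC[C@H](O[Si](C)(C)C(C)(C)C)CCCCC=C | intermediate
28 | (2S,3S,4Z,7R,11R,15R)-3-hydroxy-N-methoxy-N,2,4-trimethyl-7,11,15-tris(TBSO)henicosa-4,20-dienamide | CON(C)C(=O)[C@@H](C)[C@H](O)/C(C)=C\C[C@H](O[Si](C)(C)C(C)(C)C)CCC[C@H](O[Si](C)(C)C(C)(C)C)CCC[C@H](O[Si](C)(C)C(C)(C)C)CCCCC=C | intermediate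
29 | (2S,3S,4Z,7R,11R,15R)-N-methoxy-N,2,4-trimethyl-3,7,11,15-tetrakis(TBSO)henicosa-4,20-dienamide | CON(C)C(=O)[C@@H](C)[C@H](O[Si](C)(C)C(C)(C)C)/C(C)=C\C[C@H](O[Si](C)(C)C(C)(C)C)CCC[C@H](O[Si](C)(C)C(C)(C)C)CCC[C@H](O[Si](C)(C)C(C)(C)C)CCCCC=C | intermediate
30 | (3S,4S,5Z,8R,12R,16R)-3,5-dimethyl-4,8,12,16-tetrakis(TBSO)docosa-5,21-dien-2-one (C16–C37) | CC(=O)[C@@H](C)[C@H](O[Si](C)(C)C(C)(C)C)/C(C)=C\C[C@H](O[Si](C)(C)C(C)(C)C)CCC[C@H](O[Si](C)(C)C(C)(C)C)CCC[C@H](O[Si](C)(C)C(C)(C)C)CCCCC=C | intermediate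
31 | diisopinocampheylboron enolate of 30 (not isolated; Ipc stereochemistry not written) | C=C(OB(C1CC2CC(C1C)C2(C)C)C1CC2CC(C1C)C2(C)C)[C@@H](C)[C@H](O[Si](C)(C)C(C)(C)C)/C(C)=C\C[C@H](O[Si](C)(C)C(C)(C)C)CCC[C@H](O[Si](C)(C)C(C)(C)C)CCC[C@H](O[Si](C)(C)C(C)(C)C)CCCCC=C | intermediate
32 | C4–C37 15-hydroxy-17-ketone, (Z)-C4 iodide, octa-TBS | C/C(I)=C/C[C@H](O[Si](C)(C)C(C)(C)C)C[C@@H](O[Si](C)(C)C(C)(C)C)C[C@H](O[Si](C)(C)C(C)(C)C)C[C@@H](O[Si](C)(C)C(C)(C)C)C[C@H](O)CC(=O)[C@@H](C)[C@H](O[Si](C)(C)C(C)(C)C)/C(C)=C\C[C@H](O[Si](C)(C)C(C)(C)C)CCC[C@H](O[Si](C)(C)C(C)(C)C)CCC[C@H](O[Si](C)(C)C(C)(C)C)CCCCC=C | intermediate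
33 | C4–C37 15,17-anti diol, (Z)-C4 iodide, octa-TBS | C/C(I)=C/C[C@H](O[Si](C)(C)C(C)(C)C)C[C@@H](O[Si](C)(C)C(C)(C)C)C[C@H](O[Si](C)(C)C(C)(C)C)C[C@@H](O[Si](C)(C)C(C)(C)C)C[C@H](O)C[C@@H](O)[C@@H](C)[C@H](O[Si](C)(C)C(C)(C)C)/C(C)=C\C[C@H](O[Si](C)(C)C(C)(C)C)CCC[C@H](O[Si](C)(C)C(C)(C)C)CCC[C@H](O[Si](C)(C)C(C)(C)C)CCCCC=C | intermediate
34 | C4–C37 deca-TBS (Z)-vinyl iodide | C/C(I)=C/C[C@H](O[Si](C)(C)C(C)(C)C)C[C@@H](O[Si](C)(C)C(C)(C)C)C[C@H](O[Si](C)(C)C(C)(C)C)C[C@@H](O[Si](C)(C)C(C)(C)C)C[C@H](O[Si](C)(C)C(C)(C)C)C[C@@H](O[Si](C)(C)C(C)(C)C)[C@@H](C)[C@H](O[Si](C)(C)C(C)(C)C)/C(C)=C\C[C@H](O[Si](C)(C)C(C)(C)C)CCC[C@H](O[Si](C)(C)C(C)(C)C)CCC[C@H](O[Si](C)(C)C(C)(C)C)CCCCC=C | intermediate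
35 | (Z)-C4 vinyllithium from 34 (not isolated) | [Li]/C(C)=C\C[C@H](O[Si](C)(C)C(C)(C)C)C[C@@H](O[Si](C)(C)C(C)(C)C)C[C@H](O[Si](C)(C)C(C)(C)C)C[C@@H](O[Si](C)(C)C(C)(C)C)C[C@H](O[Si](C)(C)C(C)(C)C)C[C@@H](O[Si](C)(C)C(C)(C)C)[C@@H](C)[C@H](O[Si](C)(C)C(C)(C)C)/C(C)=C\C[C@H](O[Si](C)(C)C(C)(C)C)CCC[C@H](O[Si](C)(C)C(C)(C)C)CCC[C@H](O[Si](C)(C)C(C)(C)C)CCCCC=C | intermediate
36 | C3–C37 deca-TBS (4Z)-enal | O=C/C(C)=C\C[C@H](O[Si](C)(C)C(C)(C)C)C[C@@H](O[Si](C)(C)C(C)(C)C)C[C@H](O[Si](C)(C)C(C)(C)C)C[C@@H](O[Si](C)(C)C(C)(C)C)C[C@H](O[Si](C)(C)C(C)(C)C)C[C@@H](O[Si](C)(C)C(C)(C)C)[C@@H](C)[C@H](O[Si](C)(C)C(C)(C)C)/C(C)=C\C[C@H](O[Si](C)(C)C(C)(C)C)CCC[C@H](O[Si](C)(C)C(C)(C)C)CCC[C@H](O[Si](C)(C)C(C)(C)C)CCCCC=C | intermediate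
37 | (2R)-2-methyloxirane | C[C@@H]1CO1 | starting material
38 | (2R)-non-8-en-2-ol | C[C@@H](O)CCCCCC=C | intermediate
39 | (2R)-2-(TBSO)non-8-ene | C[C@@H](O[Si](C)(C)C(C)(C)C)CCCCCC=C | intermediate
40 | ozonide of 39 (not isolated) | C[C@@H](O[Si](C)(C)C(C)(C)C)CCCCCC1OCOO1 | intermediate
41 | (7R)-7-(TBSO)octanal | C[C@@H](O[Si](C)(C)C(C)(C)C)CCCCCC=O | intermediate
42 | (4S)-4-benzyl-3-[(2S,3R,9R)-3-hydroxy-2-methyl-9-(TBSO)decanoyl]-1,3-thiazolidine-2-thione | S=C1SC[C@H](Cc2ccccc2)N1C(=O)[C@@H](C)[C@H](O)CCCCC[C@@H](C)O[Si](C)(C)C(C)(C)C | intermediate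
43 | (4S)-4-benzyl-3-[(2S,3R,9R)-3,9-bis(TBSO)-2-methyldecanoyl]-1,3-thiazolidine-2-thione | S=C1SC[C@H](Cc2ccccc2)N1C(=O)[C@@H](C)[C@H](O[Si](C)(C)C(C)(C)C)CCCCC[C@@H](C)O[Si](C)(C)C(C)(C)C | intermediate
44 | (2S,3R,9R)-3,9-bis(TBSO)-2-methyldecanal (C41–C50) | O=C[C@@H](C)[C@H](O[Si](C)(C)C(C)(C)C)CCCCC[C@@H](C)O[Si](C)(C)C(C)(C)C | intermediate
45 | (4S,5R,6R,12R)-6,12-bis(TBSO)-5-methyltridec-1-yn-4-ol | C#CC[C@H](O)[C@@H](C)[C@H](O[Si](C)(C)C(C)(C)C)CCCCC[C@@H](C)O[Si](C)(C)C(C)(C)C | intermediate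
46 | (4S,5R,6R,12R)-1-iodo-6,12-bis(TBSO)-5-methyltridec-1-yn-4-ol | IC#CC[C@H](O)[C@@H](C)[C@H](O[Si](C)(C)C(C)(C)C)CCCCC[C@@H](C)O[Si](C)(C)C(C)(C)C | intermediate
47 | (1Z,4S,5R,6R,12R)-1-iodo-6,12-bis(TBSO)-5-methyltridec-1-en-4-ol (C38–C50) | I/C=C\C[C@H](O)[C@@H](C)[C@H](O[Si](C)(C)C(C)(C)C)CCCCC[C@@H](C)O[Si](C)(C)C(C)(C)C | intermediate
48 | (1Z,4S,5R,6R,12R)-1-iodo-6,12-bis(TBSO)-5-methyltridec-1-en-4-yl [bis(2,2,2-trifluoroethoxy)phosphoryl]acetate | I/C=C\C[C@@H]([C@@H](C)[C@H](O[Si](C)(C)C(C)(C)C)CCCCC[C@@H](C)O[Si](C)(C)C(C)(C)C)OC(=O)CP(=O)(OCC(F)(F)F)OCC(F)(F)F | intermediate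
49 | potassium phosphonate carbanion of 48 (not isolated) | [K+].I/C=C\C[C@@H]([C@@H](C)[C@H](O[Si](C)(C)C(C)(C)C)CCCCC[C@@H](C)O[Si](C)(C)C(C)(C)C)OC(=O)[CH-]P(=O)(OCC(F)(F)F)OCC(F)(F)F | intermediate
50 | seco-ester: dodeca-TBS C1–C37 (2Z,4Z)-dienoate of alcohol 47 | CC(=C/C[C@H](O[Si](C)(C)C(C)(C)C)C[C@@H](O[Si](C)(C)C(C)(C)C)C[C@H](O[Si](C)(C)C(C)(C)C)C[C@@H](O[Si](C)(C)C(C)(C)C)C[C@H](O[Si](C)(C)C(C)(C)C)C[C@@H](O[Si](C)(C)C(C)(C)C)[C@@H](C)[C@H](O[Si](C)(C)C(C)(C)C)/C(C)=C\C[C@H](O[Si](C)(C)C(C)(C)C)CCC[C@H](O[Si](C)(C)C(C)(C)C)CCC[C@H](O[Si](C)(C)C(C)(C)C)CCCCC=C)/C=C\C(=O)O[C@@H](C/C=C\I)[C@@H](C)[C@H](O[Si](C)(C)C(C)(C)C)CCCCC[C@@H](C)O[Si](C)(C)C(C)(C)C | intermediate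
51 | C37 alkyl-9-BBN borane of 50 (not isolated) | CC(=C/C[C@H](O[Si](C)(C)C(C)(C)C)C[C@@H](O[Si](C)(C)C(C)(C)C)C[C@H](O[Si](C)(C)C(C)(C)C)C[C@@H](O[Si](C)(C)C(C)(C)C)C[C@H](O[Si](C)(C)C(C)(C)C)C[C@@H](O[Si](C)(C)C(C)(C)C)[C@@H](C)[C@H](O[Si](C)(C)C(C)(C)C)/C(C)=C\C[C@H](O[Si](C)(C)C(C)(C)C)CCC[C@H](O[Si](C)(C)C(C)(C)C)CCC[C@H](O[Si](C)(C)C(C)(C)C)CCCCCCB1C2CCCC1CCC2)/C=C\C(=O)O[C@@H](C/C=C\I)[C@@H](C)[C@H](O[Si](C)(C)C(C)(C)C)CCCCC[C@@H](C)O[Si](C)(C)C(C)(C)C | intermediate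
52 | dodeca-TBS 42-membered macrolactone | CC1=C/C[C@H](O[Si](C)(C)C(C)(C)C)C[C@@H](O[Si](C)(C)C(C)(C)C)C[C@H](O[Si](C)(C)C(C)(C)C)C[C@@H](O[Si](C)(C)C(C)(C)C)C[C@H](O[Si](C)(C)C(C)(C)C)C[C@@H](O[Si](C)(C)C(C)(C)C)[C@@H](C)[C@H](O[Si](C)(C)C(C)(C)C)/C(C)=C\C[C@H](O[Si](C)(C)C(C)(C)C)CCC[C@H](O[Si](C)(C)C(C)(C)C)CCC[C@H](O[Si](C)(C)C(C)(C)C)CCCCCC/C=C\C[C@@H]([C@@H](C)[C@H](O[Si](C)(C)C(C)(C)C)CCCCC[C@@H](C)O[Si](C)(C)C(C)(C)C)OC(=O)/C=C\1 | intermediate
53 | CNP0392687.2 | CC1=C/C[C@H](O)C[C@@H](O)C[C@H](O)C[C@@H](O)C[C@H](O)C[C@@H](O)[C@@H](C)[C@H](O)/C(C)=C\C[C@H](O)CCC[C@H](O)CCC[C@H](O)CCCCCC/C=C\C[C@@H]([C@@H](C)[C@H](O)CCCCC[C@@H](C)O)OC(=O)/C=C\1 | target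

**Totals and risks**

Total step count: 40. Longest linear sequence: 23 steps (steps 8–27 from alcohol 11, then steps 38–40).

Steps most likely to fail:

1. Step 39 (macrocyclisation). The risk is that, at high dilution, intramolecular transmetalation of the C37 borane is too slow and the material is lost to protodeboronation, β-hydride elimination or oligomerisation. The fallback still closes the ring at C37–C38 but by an intramolecular Negishi coupling. Setting out from 50, hydroboration with 9-BBN and NaBO3 oxidation would give the primary C37 alcohol of the seco-ester F1. I2/PPh3/imidazole would give the primary C37 iodide F2. Activated zinc dust in THF at 35 °C, which inserts into primary alkyl iodides but not into alkenyl iodides, would give the C37 alkylzinc iodide F3. Slow addition of F3 to Pd(PPh3)4 in THF/NMP at 40 °C would cyclise it, rejoining the route at 52.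

2. Step 24 (aldol union). The risk is poor facial selectivity at C15, because the C19 silyl ether gives only a weak enolate bias and the Ipc reagent control for methyl ketones is moderate. The fallback moves the control to the aldehyde in an open transition state. Setting out from 30, LiHMDS/TMSCl at −78 °C would give the kinetic trimethylsilyl enol ether of ketone 30 F4. BF3·OEt2-mediated Mukaiyama aldol addition of F4 to aldehyde 10 in CH2Cl2 at −78 °C (polar 1,3-anti induction from the C13 silyloxy group) would rejoin the route at 32.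

3. Step 38 (Still–Gennari union). The risk is erosion of the 2Z selectivity, or isomerisation or sluggish reaction of the hindered α-methyl (Z)-enal under the basic conditions. The fallback installs C1–C3 by a stereoretentive cross-coupling and joins the halves by esterification. Setting out from vinyl iodide 34, Stille coupling with ethyl (Z)-3-(tributylstannyl)acrylate [Pd2(dba)3, AsPh3, CuI, NMP, rt] would give the ethyl (2Z,4Z)-dienoate F5. Me3SnOH in 1,2-dichloroethane at 80 °C would give the (2Z,4Z)-dienoic acid F6. Yamaguchi esterification of F6 with alcohol 47 (2,4,6-trichlorobenzoyl chloride, Et3N; then 47, DMAP, toluene, 0 °C → rt, short contact time) would rejoin the route at 50.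

**Further compounds**

F1 | step 39 | C37 primary alcohol of the seco-ester | CC(=C/C[C@H](O[Si](C)(C)C(C)(C)C)C[C@@H](O[Si](C)(C)C(C)(C)C)C[C@H](O[Si](C)(C)C(C)(C)C)C[C@@H](O[Si](C)(C)C(C)(C)C)C[C@H](O[Si](C)(C)C(C)(C)C)C[C@@H](O[Si](C)(C)C(C)(C)C)[C@@H](C)[C@H](O[Si](C)(C)C(C)(C)C)/C(C)=C\C[C@H](O[Si](C)(C)C(C)(C)C)CCC[C@H](O[Si](C)(C)C(C)(C)C)CCC[C@H](O[Si](C)(C)C(C)(C)C)CCCCCCO)/C=C\C(=O)O[C@@H](C/C=C\I)[C@@H](C)[C@H](O[Si](C)(C)C(C)(C)C)CCCCC[C@@H](C)O[Si](C)(C)C(C)(C)C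
F2 | step 39 | C37 primary iodide of the seco-ester | CC(=C/C[C@H](O[Si](C)(C)C(C)(C)C)C[C@@H](O[Si](C)(C)C(C)(C)C)C[C@H](O[Si](C)(C)C(C)(C)C)C[C@@H](O[Si](C)(C)C(C)(C)C)C[C@H](O[Si](C)(C)C(C)(C)C)C[C@@H](O[Si](C)(C)C(C)(C)C)[C@@H](C)[C@H](O[Si](C)(C)C(C)(C)C)/C(C)=C\C[C@H](O[Si](C)(C)C(C)(C)C)CCC[C@H](O[Si](C)(C)C(C)(C)C)CCC[C@H](O[Si](C)(C)C(C)(C)C)CCCCCCI)/C=C\C(=O)O[C@@H](C/C=C\I)[C@@H](C)[C@H](O[Si](C)(C)C(C)(C)C)CCCCC[C@@H](C)O[Si](C)(C)C(C)(C)C
F3 | step 39 | C37 alkylzinc iodide of the seco-ester | CC(=C/C[C@H](O[Si](C)(C)C(C)(C)C)C[C@@H](O[Si](C)(C)C(C)(C)C)C[C@H](O[Si](C)(C)C(C)(C)C)C[C@@H](O[Si](C)(C)C(C)(C)C)C[C@H](O[Si](C)(C)C(C)(C)C)C[C@@H](O[Si](C)(C)C(C)(C)C)[C@@H](C)[C@H](O[Si](C)(C)C(C)(C)C)/C(C)=C\C[C@H](O[Si](C)(C)C(C)(C)C)CCC[C@H](O[Si](C)(C)C(C)(C)C)CCC[C@H](O[Si](C)(C)C(C)(C)C)CCCCCC[Zn]I)/C=C\C(=O)O[C@@H](C/C=C\I)[C@@H](C)[C@H](O[Si](C)(C)C(C)(C)C)CCCCC[C@@H](C)O[Si](C)(C)C(C)(C)C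
F4 | step 24 | trimethylsilyl enol ether of ketone 30 | C=C(O[Si](C)(C)C)[C@@H](C)[C@H](O[Si](C)(C)C(C)(C)C)/C(C)=C\C[C@H](O[Si](C)(C)C(C)(C)C)CCC[C@H](O[Si](C)(C)C(C)(C)C)CCC[C@H](O[Si](C)(C)C(C)(C)C)CCCCC=C
F5 | step 38 | ethyl (2Z,4Z)-dienoate (C1–C37, deca-TBS) | CCOC(=O)/C=C\C(C)=C/C[C@H](O[Si](C)(C)C(C)(C)C)C[C@@H](O[Si](C)(C)C(C)(C)C)C[C@H](O[Si](C)(C)C(C)(C)C)C[C@@H](O[Si](C)(C)C(C)(C)C)C[C@H](O[Si](C)(C)C(C)(C)C)C[C@@H](O[Si](C)(C)C(C)(C)C)[C@@H](C)[C@H](O[Si](C)(C)C(C)(C)C)/C(C)=C\C[C@H](O[Si](C)(C)C(C)(C)C)CCC[C@H](O[Si](C)(C)C(C)(C)C)CCC[C@H](O[Si](C)(C)C(C)(C)C)CCCCC=C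
F6 | step 38 | (2Z,4Z)-dienoic acid (C1–C37, deca-TBS) | OC(=O)/C=C\C(C)=C/C[C@H](O[Si](C)(C)C(C)(C)C)C[C@@H](O[Si](C)(C)C(C)(C)C)C[C@H](O[Si](C)(C)C(C)(C)C)C[C@@H](O[Si](C)(C)C(C)(C)C)C[C@H](O[Si](C)(C)C(C)(C)C)C[C@@H](O[Si](C)(C)C(C)(C)C)[C@@H](C)[C@H](O[Si](C)(C)C(C)(C)C)/C(C)=C\C[C@H](O[Si](C)(C)C(C)(C)C)CCC[C@H](O[Si](C)(C)C(C)(C)C)CCC[C@H](O[Si](C)(C)C(C)(C)C)CCCCC=C
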